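**Two slow steps.** Two slow steps race in this flask: electrophile takes anion to make target, and acidic substrate takes target away as side product. I assumed that the proton exchange between acidic substrate and free base stays at its balance. Then c(anion) = K·c(acidic substrate)·c(free base)/c(protonated base). Acidic substrate cancels from the ratio of the two rates, leaving a constant, a selectivity factor, times c(target)·c(protonated base)/(c(electrophile)·c(free base)).

common to all: acidic substrate 0.40 M

| flask | free base | electrophile | protic impurity | temperature | remark | time |
|---|---|---|---|---|---|---|
| dusk | 1.2 equiv | 1.3 equiv | 0.080 M | 80 °C | run made earlier |  |
| eta | 1.20 equiv | 1.30 equiv | 0.0400 M | 80 °C |  | 2.0 h |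
| alpha | 1.20 equiv | 1.30 equiv | 0.0400 M | 55 °C |  | 2.0 h |
| zeta | 1.20 equiv | 1.30 equiv | 0.0400 M |  | at 55 °C until 1.0 h, from then on at 80 °C | 2.0 h |

dusk run (percent of the acidic substrate charged): time / min: target / % = 1.33: 23.4; 4.00: 44.1; 6.00: 51.1; 10.0: 59.0; 15.0: 62.9; 20.0: 64.8; 25.0: 65.4

(scatter of a reading: 0.3 percentage points)

- in percentages every species weighs as the acidic substrate in it: one side product counts as two
- steps thought possible: acidic substrate + free base <-> protonated base + anion; electrophile + anion -> target; electrophile + protic impurity -> quenched reagent; acidic substrate + target -> side product
- the earlier runs do not show what temperature does; that part of a forecast is a guess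
- no earlier run changes the charge of protic impurity; that part of a forecast is a guess

- the flask that comes out highest in amount of target, in percent of the acidic substrate charged, or "all alike" when all lie within 1.5 percentage points (eta / alpha / zeta / all alike)
- target at the end, in percent of the acidic substrate charged, eta
- target at the end, in percent of the acidic substrate charged, alpha
- target at the end, in percent of the acidic substrate charged, zeta

**Charge number.** I evaluated that quotient at half conversion, with no loss yet and with protic impurity counted as taking its own amount of electrophile. The dusk run gives 0.595. For eta the charge number, that quotient in amounts per acidic substrate charged, is 0.510, smaller than the dusk run's. It says how well placed the side step is against the main one.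

**Reading it.** The last dusk reading gives a leak ratio, substrate not in target per substrate in target, of 0.529. I took this ratio as proportional to the charge number at one temperature. Eta then has a leak ratio of 0.453, so I reckoned its target at 68.8%.

**One number enough?** Alpha and zeta have eta's charges, so they have its charge number, but that number holds no temperature. The factor was read at 80 °C, so my figure of 68.8% for alpha and zeta was a guess.

**The result.** The forecast gave 68% for eta, 66% for alpha and 69% for zeta, and it named zeta highest: “Zeta finishes conversion and keeps part of that gain”. The flasks gave 68.2%, 78.3% and 74.9%, with alpha highest.

    acidic substrate + free base ⇌ protonated base + anion, settled at all times (K = 0.730, ΔH = −29.0 kJ mol⁻¹)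
    electrophile + anion → target (k = 0.920 L mol⁻¹ min⁻¹, Ea = 51.0 kJ mol⁻¹)
    electrophile + protic impurity → quenched reagent (k = 0.220 L mol⁻¹ min⁻¹, Ea = 82.0 kJ mol⁻¹)
    acidic substrate + target → side product (k = 0.130 L mol⁻¹ min⁻¹, Ea = 57.0 kJ mol⁻¹)
    (constants at 80 °C)

**The cold flask.** Alpha's leak ratio was 0.277 on the charge number 0.510, against 0.466 for eta, so one charge number had gone with two leak ratios at the two temperatures. The side step is the main reason for alpha's shortfall: in a run of alpha without it, target goes from 78.3% to 91.5%. A neighbour of alpha with 5.20 equiv of electrophile has a charge number of 0.0776. This scales alpha's leak ratio to 0.0422 and gives target of 96.0%, and that flask gave 96.1%.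

The data were computed for substances that don't exist; the scatter is artificial.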